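**Retrosynthetic overview**
1. The enyne is cut at its C(sp)–C(sp2) bond (Sonogashira): a 2-ethynyl oxolane plus (1Z,9E)-1-bromo-10-iododeca-1,9-diene, the latter made from deca-1,9-diyne.
2. The ethynyl group comes from a formyl group, and this from a CH2–S(O)Tol arm on C2 (Pummerer), which the ring closure leaves behind.
3. The oxolane ring is the only ring and is formed once, in step 7, by making C2–C3: a primary C3 radical, released by decarboxylation of an N-acyloxyphthalimide, closes 5-exo-trig onto C2 of a (Z)-β-alkoxyvinyl (S)-sulfoxide.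
4. The enabling feature is ring oxygen O1 between C5 and C2: O1–C2 can be carried as an enol ether whose C2 is the β-carbon of a vinylogous sulfinate, and C3 lies at the end of the chain C3–C4–C5–O1–C2. C3 (with the carbon lost as CO2), C4 and C5 are the ring carbons of a γ-lactone of the L-glutamic acid series, whose C5 stereocentre is the only one bought.
5. The acyclic precursor comes from opening that lactone and adding the C5 alkoxide to (S)-ethynyl p-tolyl sulfoxide; the ester side chain comes from Giese addition of the iodomethyl lactone to tert-butyl acrylate.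

Key step: step 7

Remark: C2 is the ring carbon bearing the enyne, C5 the ring carbon bearing the butanoate chain and O1 the oxygen between them; the sense of induction at sulfur follows the allylic-strain model given in step 7 and is an assumption of the proposal.

**Route**

Step 1
Reactants: 1 (1S,2R,5S)-menthyl (R)-4-methylbenzenesulfinate; 2 ethynyltrimethylsilane
Product: 4 (R)-trimethyl{[(4-methylphenyl)sulfinyl]ethynyl}silane, via [(trimethylsilyl)ethynyl]magnesium bromide 3 (not isolated)
Conditions: 2, EtMgBr, THF, 0 °C → rt; then 1, PhMe, −20 °C; H2O work-up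
Reagents that add atoms: ethylmagnesium bromide, CC[Mg]Br (its MgBr unit is held only by intermediate 3; none of its atoms reach 4)
Why: Andersen sulfoxide synthesis, in which the alkynyl Grignard reagent displaces mentholate at sulfur with inversion, so the (R)-sulfinate should give the spatial arrangement needed later (descriptor R here only because the silylethynyl group outranks tolyl).

Step 2
Reactants: 4 (R)-trimethyl{[(4-methylphenyl)sulfinyl]ethynyl}silane
Product: 5 (S)-1-(ethynesulfinyl)-4-methylbenzene
Conditions: n-Bu4NF, AcOH, THF, −40 → 0 °C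
Reagents that add atoms: none
Why: Fluoride-induced C(sp)–Si cleavage, buffered with acetic acid so that no nucleophile adds to the alkynyl sulfoxide; sulfur is untouched and the descriptor becomes S only because ethynyl ranks below tolyl.

Step 3
Reactants: 6 (5S)-5-(hydroxymethyl)oxolan-2-one
Product: 7 (5S)-5-(iodomethyl)oxolan-2-one
Conditions: I2, PPh3, imidazole, CH2Cl2, 0 °C → rt
Reagents that add atoms: iodine, II
Why: Appel-type iodination (Garegg–Samuelsson conditions) of a primary alcohol by SN2 displacement of the alkoxyphosphonium ion; the stereocentre is not involved.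

Step 4
Reactants: 7 (5S)-5-(iodomethyl)oxolan-2-one; 8 tert-butyl prop-2-enoate
Product: 9 tert-butyl 4-[(2R)-5-oxooxolan-2-yl]butanoate
Conditions: 8 (excess), (Me3Si)3SiH (slow addition), AIBN (cat.), PhMe, 80 °C
Reagents that add atoms: none
Why: Giese reaction, in which the primary radical from the iodide adds to the acrylate β-carbon and the α-ester radical is reduced by the silane in a chain process; the stereocentre is untouched (S becomes R by priority change only).

Step 5
Reactants: 9 tert-butyl 4-[(2R)-5-oxooxolan-2-yl]butanoate; 5 (S)-1-(ethynesulfinyl)-4-methylbenzene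
Product: 11 (4R)-8-tert-butoxy-4-({(Z)-2-[(S)-4-methylbenzenesulfinyl]ethenyl}oxy)-8-oxooctanoic acid, via sodium (4R)-8-tert-butoxy-4-hydroxy-8-oxooctanoate 10 (not isolated)
Conditions: NaOH (1.0 equiv), THF/H2O, 0 °C → rt; evaporate, PhMe azeotrope; then 5, KN(SiMe3)2 (0.2 equiv), THF/DMF, −40 → 0 °C; aq. NaH2PO4
Reagents that add atoms: sodium hydroxide, [Na+].[OH-]
Why: Hydroxide should open the lactone while the tert-butyl ester resists, the carboxylate cannot re-lactonise, and oxa-Michael anti-addition of the C4 alkoxide to the alkynyl sulfoxide with kinetic protonation of the vinyl anion should give the (Z)-alkene with both stereocentres untouched.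

Step 6
Reactants: 11 (4R)-8-tert-butoxy-4-({(Z)-2-[(S)-4-methylbenzenesulfinyl]ethenyl}oxy)-8-oxooctanoic acid; 12 N-hydroxyphthalimide
Product: 13 8-tert-butyl 1-(1,3-dioxoisoindolin-2-yl) (4R)-4-({(Z)-2-[(S)-4-methylbenzenesulfinyl]ethenyl}oxy)octanedioate
Conditions: N,N'-diisopropylcarbodiimide, DMAP (cat.), CH2Cl2, 0 °C → rt
Reagents that add atoms: none
Why: Steglich-type carbodiimide esterification, which should turn the acid into a redox-active ester without touching the enol ether or the sulfoxide.

Step 7
Reactants: 13 8-tert-butyl 1-(1,3-dioxoisoindolin-2-yl) (4R)-4-({(Z)-2-[(S)-4-methylbenzenesulfinyl]ethenyl}oxy)octanedioate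
Product: 14 tert-butyl 4-[(2R,5S)-5-{[(S)-4-methylbenzenesulfinyl]methyl}oxolan-2-yl]butanoate
Conditions: Ru(bpy)3(PF6)2 (1 mol%), Hantzsch ester (1.5 equiv), i-Pr2NEt·HBF4 (1 equiv), CH2Cl2 (degassed, dilute), blue LEDs, 0 °C
Reagents that add atoms: none
Why: The photoexcited ruthenium complex is reductively quenched by Hantzsch ester and passes an electron to the phthalimide ester, which fragments to phthalimide anion, CO2 and the primary C3 radical; this adds to C2 of the vinyl sulfoxide and the α-sulfinyl radical is quenched by hydrogen transfer from the Hantzsch ester. The closest known reaction types are the decarboxylative Giese addition of N-acyloxyphthalimides under visible-light catalysis and the radical cyclisation of β-alkoxyvinyl sulfoxides and β-alkoxyacrylates to 2,5-disubstituted oxolanes, here merged in one intramolecular event. The oxolane ring closes 5-exo-trig, the nucleophilic alkyl radical bonding to the electrophilic β-carbon C2 and not to the α-carbon (6-endo), because of the polarisation of the vinylogous sulfinate. The new stereocentre C2 is controlled by sulfur: on the (Z)-alkene allylic strain places the sulfur lone pair in the alkene plane towards O1, so that S–O and p-tolyl lie on opposite faces and the radical should add anti to p-tolyl, which for the (S)-sulfoxide makes C2 (S), trans to the C5 side chain. The selectivity needed is this reagent control over the intrinsic cis preference of the 3-substituted 4-oxahex-5-enyl radical, which the (Z)-geometry, the low temperature and the fast closure onto an activated acceptor should secure. Chemoselectivity rests on the redox-active ester being the only group reducible by the reduced photocatalyst, the tert-butyl ester and the sulfoxide being inert.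

Step 8
Reactants: 14 tert-butyl 4-[(2R,5S)-5-{[(S)-4-methylbenzenesulfinyl]methyl}oxolan-2-yl]butanoate
Product: 16 tert-butyl 4-[(2R,5S)-5-formyloxolan-2-yl]butanoate, via tert-butyl 4-[(2R,5S)-5-{[(4-methylphenyl)sulfanyl](trifluoroacetoxy)methyl}oxolan-2-yl]butanoate 15 (not isolated)
Conditions: (CF3CO)2O, 2,4,6-collidine, MeCN, 0 °C; then aq. NaHCO3, 0 °C → rt
Reagents that add atoms: trifluoroacetic anhydride, O=C(OC(=O)C(F)(F)F)C(F)(F)F
Why: Pummerer rearrangement (O-acylation, thionium ion, capture by trifluoroacetate) followed by mild hydrolysis of the O,S-acetal should release the aldehyde and remove the sulfur auxiliary, the collidine buffer protecting the tert-butyl ester and C2.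

Step 9
Reactants: 16 tert-butyl 4-[(2R,5S)-5-formyloxolan-2-yl]butanoate
Product: 17 tert-butyl 4-[(2R,5S)-5-ethynyloxolan-2-yl]butanoate
Conditions: dimethyl (1-diazo-2-oxopropyl)phosphonate, K2CO3, MeOH, 0 °C → rt (crude 16 used at once)
Reagents that add atoms: dimethyl (1-diazo-2-oxopropyl)phosphonate, COP(=O)(OC)C(=[N+]=[N-])C(C)=O
Why: Ohira–Bestmann modification of the Seyferth–Gilbert homologation (diazomethylphosphonate anion adds to the aldehyde, phosphate is lost and the alkylidene carbene undergoes a 1,2-hydrogen shift), whose mild carbonate conditions should limit epimerisation of the α-alkoxy aldehyde.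

Step 10
Reactants: 17 tert-butyl 4-[(2R,5S)-5-ethynyloxolan-2-yl]butanoate
Product: 19 methyl 4-[(2R,5S)-5-ethynyloxolan-2-yl]butanoate, via 4-[(2R,5S)-5-ethynyloxolan-2-yl]butanoic acid 18 (not isolated)
Conditions: CF3CO2H/CH2Cl2, 0 °C → rt; concentrate; then Me3SiCHN2, MeOH/PhMe, 0 °C
Reagents that add atoms: (trimethylsilyl)diazomethane, C[Si](C)(C)C=[N+]=[N-]
Why: Acidolysis of the tert-butyl ester with loss of isobutene, then O-methylation of the acid by the methyldiazonium species formed from the silyl diazomethane and methanol; the change is safe at this stage because the C5 oxygen is now a ring ether.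

Step 11
Reactants: 20 deca-1,9-diyne
Product: 22 (1E)-1-iododec-1-en-9-yne, via chlorobis(cyclopentadienyl)[(1E)-dec-1-en-9-yn-1-yl]zirconium 21 (not isolated)
Conditions: Cp2Zr(H)Cl (substoichiometric to 20), THF, rt; then I2, 0 °C
Reagents that add atoms: Cp2Zr(H)Cl, [H][Zr](Cl)(C1C=CC=C1)C1C=CC=C1 (zirconium is held only by intermediate 21); iodine, II
Why: Hydrozirconation (syn addition with zirconium at the terminal carbon) followed by iodinolysis with retention should give the (E)-iodoalkene, the diyne being kept in excess to favour reaction at one end only.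

Step 12
Reactants: 22 (1E)-1-iododec-1-en-9-yne
Product: 23 (1E)-10-bromo-1-iododec-1-en-9-yne
Conditions: N-bromosuccinimide, AgNO3 (cat.), acetone, rt, dark
Reagents that add atoms: N-bromosuccinimide, O=C1CCC(=O)N1Br
Why: Silver-catalysed electrophilic bromination of a terminal alkyne through the silver acetylide, which should leave the iodoalkene untouched.

Step 13
Reactants: 23 (1E)-10-bromo-1-iododec-1-en-9-yne
Product: 24 (1Z,9E)-1-bromo-10-iododeca-1,9-diene
Conditions: 2-nitrobenzenesulfonohydrazide, Et3N, THF/i-PrOH, rt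
Reagents that add atoms: none
Why: Diimide reduction, a concerted syn transfer of two hydrogens that should turn the bromoalkyne into the (Z)-bromoalkene; the haloalkyne is expected to react much faster than the iodoalkene, and the reagent is limited.

Step 14
Reactants: 19 methyl 4-[(2R,5S)-5-ethynyloxolan-2-yl]butanoate; 24 (1Z,9E)-1-bromo-10-iododeca-1,9-diene
Product: 25 methyl 4-[(2R,5S)-5-[(3E,11Z)-12-bromododeca-3,11-dien-1-yn-1-yl]oxolan-2-yl]butanoate
Conditions: Pd(PPh3)4 (5 mol%), CuI (10 mol%), i-Pr2NH, THF, 0 °C → rt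
Reagents that add atoms: none
Why: Sonogashira coupling, in which zerovalent palladium should insert into the C–I bond far faster than into the C–Br bond at low temperature, with both alkene geometries retained.

**Compound list**
1 | (1S,2R,5S)-menthyl (R)-4-methylbenzenesulfinate | C[C@H]1CC[C@@H]([C@H](C1)O[S@@](=O)c1ccc(C)cc1)C(C)C | starting material
2 | ethynyltrimethylsilane | C[Si](C)(C)C#C | starting material
3 | [(trimethylsilyl)ethynyl]magnesium bromide | C[Si](C)(C)C#C[Mg]Br | intermediate
4 | (R)-trimethyl{[(4-methylphenyl)sulfinyl]ethynyl}silane | C[Si](C)(C)C#C[S@](=O)c1ccc(C)cc1 | intermediate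
5 | (S)-1-(ethynesulfinyl)-4-methylbenzene | C#C[S@](=O)c1ccc(C)cc1 | intermediate
6 | (5S)-5-(hydroxymethyl)oxolan-2-one | OC[C@@H]1CCC(=O)O1 | starting material
7 | (5S)-5-(iodomethyl)oxolan-2-one | IC[C@@H]1CCC(=O)O1 | intermediate
8 | tert-butyl prop-2-enoate | C=CC(=O)OC(C)(C)C | starting material
9 | tert-butyl 4-[(2R)-5-oxooxolan-2-yl]butanoate | CC(C)(C)OC(=O)CCC[C@@H]1CCC(=O)O1 | intermediate
10 | sodium (4R)-8-tert-butoxy-4-hydroxy-8-oxooctanoate | CC(C)(C)OC(=O)CCC[C@@H](O)CCC(=O)[O-].[Na+] | intermediate
11 | (4R)-8-tert-butoxy-4-({(Z)-2-[(S)-4-methylbenzenesulfinyl]ethenyl}oxy)-8-oxooctanoic acid | CC(C)(C)OC(=O)CCC[C@@H](O/C=C\[S@](=O)c1ccc(C)cc1)CCC(=O)O | intermediate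
12 | N-hydroxyphthalimide | ON1C(=O)c2ccccc2C1=O | starting material
13 | 8-tert-butyl 1-(1,3-dioxoisoindolin-2-yl) (4R)-4-({(Z)-2-[(S)-4-methylbenzenesulfinyl]ethenyl}oxy)octanedioate | CC(C)(C)OC(=O)CCC[C@@H](O/C=C\[S@](=O)c1ccc(C)cc1)CCC(=O)ON1C(=O)c2ccccc2C1=O | intermediate
14 | tert-butyl 4-[(2R,5S)-5-{[(S)-4-methylbenzenesulfinyl]methyl}oxolan-2-yl]butanoate | CC(C)(C)OC(=O)CCC[C@@H]1CC[C@@H](C[S@](=O)c2ccc(C)cc2)O1 | intermediate
15 | tert-butyl 4-[(2R,5S)-5-{[(4-methylphenyl)sulfanyl](trifluoroacetoxy)methyl}oxolan-2-yl]butanoate (both epimers at the acetal carbon) | CC(C)(C)OC(=O)CCC[C@@H]1CC[C@@H](C(OC(=O)C(F)(F)F)Sc2ccc(C)cc2)O1 | intermediate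
16 | tert-butyl 4-[(2R,5S)-5-formyloxolan-2-yl]butanoate | CC(C)(C)OC(=O)CCC[C@@H]1CC[C@@H](C=O)O1 | intermediate
17 | tert-butyl 4-[(2R,5S)-5-ethynyloxolan-2-yl]butanoate | CC(C)(C)OC(=O)CCC[C@@H]1CC[C@@H](C#C)O1 | intermediate
18 | 4-[(2R,5S)-5-ethynyloxolan-2-yl]butanoic acid | OC(=O)CCC[C@@H]1CC[C@@H](C#C)O1 | intermediate
19 | methyl 4-[(2R,5S)-5-ethynyloxolan-2-yl]butanoate | COC(=O)CCC[C@@H]1CC[C@@H](C#C)O1 | intermediate
20 | deca-1,9-diyne | C#CCCCCCCC#C | starting material
21 | chlorobis(cyclopentadienyl)[(1E)-dec-1-en-9-yn-1-yl]zirconium | Cl[Zr](/C=C/CCCCCCC#C)(C1C=CC=C1)C1C=CC=C1 | intermediate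
22 | (1E)-1-iododec-1-en-9-yne | C#CCCCCCC/C=C/I | intermediate
23 | (1E)-10-bromo-1-iododec-1-en-9-yne | BrC#CCCCCCC/C=C/I | intermediate
24 | (1Z,9E)-1-bromo-10-iododeca-1,9-diene | Br/C=C\CCCCCC/C=C/I | intermediate
25 | methyl 4-[(2R,5S)-5-[(3E,11Z)-12-bromododeca-3,11-dien-1-yn-1-yl]oxolan-2-yl]butanoate | COC(=O)CCC[C@@H]1CC[C@@H](C#C/C=C/CCCCCC/C=C\Br)O1 | target

**Step count**
Total step count: 14. Longest linear sequence: 9 steps (steps 3, 4, 5, 6, 7, 8, 9, 10 and 14 from compound 6; the branch from compound 1 through steps 1, 2, 5–10 and 14 is equally long).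

**Steps most likely to fail**

Step 7. The sulfinyl group may not override the intrinsic cis preference of the cyclising radical, the sense of induction may be opposite to the model, or reversible radical addition may isomerise the (Z)-acceptor, so that facial selectivity at C2 is poor. The fallback closes the ring by C–O bond formation with known trans selectivity; it sets out from 9 and comes back at 16. Lactone 9 is reduced with i-Bu2AlH (CH2Cl2, −78 °C) to the lactol tert-butyl 4-[(2R)-5-hydroxyoxolan-2-yl]butanoate F1. Wittig methylenation (Ph3P=CH2 from Ph3PCH3Br and KOt-Bu, THF) opens it to tert-butyl (5R)-5-hydroxynon-8-enoate F2. Mukaiyama aerobic oxidative cyclisation (Co(modp)2, the bis(1-morpholinocarbamoyl-4,4-dimethyl-1,3-pentanedionato) complex of divalent cobalt, O2, t-BuOOH, i-PrOH, 50 °C) is expected to give the 2,5-trans alcohol tert-butyl 4-[(2R,5S)-5-(hydroxymethyl)oxolan-2-yl]butanoate F3. Dess–Martin oxidation then gives aldehyde 16.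

Step 5. The C4 alkoxide may attack the tert-butyl ester (acyl transfer to a six-membered lactone), the carboxylate–alkoxide may be poorly soluble, the vinyl sulfoxide may drift from Z to E under base, and unreacted hydroxy acid re-lactonises on acidification. The fallback carries the carboxyl carbon as a protected primary alcohol during O-vinylation; it sets out from 9 and comes back at 11. Lactone 9 is reduced with LiBH4 (THF, 0 °C → rt, tert-butyl ester retained) to tert-butyl (5R)-5,8-dihydroxyoctanoate F4. The primary hydroxyl is silylated (t-BuMe2SiCl, imidazole, CH2Cl2, −20 °C) to tert-butyl (5R)-8-{[tert-butyl(dimethyl)silyl]oxy}-5-hydroxyoctanoate F5. Addition to 5 (KN(SiMe3)2 cat., THF, −40 → 0 °C) gives tert-butyl (5R)-8-{[tert-butyl(dimethyl)silyl]oxy}-5-({(Z)-2-[(S)-4-methylbenzenesulfinyl]ethenyl}oxy)octanoate F6. HF·pyridine (THF/pyridine, 0 °C) frees tert-butyl (5R)-8-hydroxy-5-({(Z)-2-[(S)-4-methylbenzenesulfinyl]ethenyl}oxy)octanoate F7. Oxidation with TEMPO (cat.)/PhI(OAc)2 in MeCN/H2O takes the primary alcohol to acid 11.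

Step 14. After the C–I coupling, zerovalent palladium may insert into the (Z)-C–Br bond (double coupling, oligomers), or the bromoalkene may isomerise, so chemoselectivity is lost. The fallback installs the bromoalkene last; it sets out from 19 and comes back at 25. Commercial non-8-yn-1-ol is converted (Cp2Zr(H)Cl, THF; then I2) into (8E)-9-iodonon-8-en-1-ol F8. Sonogashira coupling of F8 with 19 (Pd(PPh3)4, CuI, i-Pr2NH, THF) gives methyl 4-[(2R,5S)-5-[(3E)-11-hydroxyundec-3-en-1-yn-1-yl]oxolan-2-yl]butanoate F9. Dess–Martin oxidation gives methyl 4-[(2R,5S)-5-[(3E)-11-oxoundec-3-en-1-yn-1-yl]oxolan-2-yl]butanoate F10. A Z-selective Wittig reaction with Ph3P=CHBr (from (bromomethyl)triphenylphosphonium bromide and KOt-Bu, THF, −78 °C) then gives 25.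

**Further compounds**
F1 | step 7 | tert-butyl 4-[(2R)-5-hydroxyoxolan-2-yl]butanoate (anomer mixture) | CC(C)(C)OC(=O)CCC[C@@H]1CCC(O)O1
F2 | step 7 | tert-butyl (5R)-5-hydroxynon-8-enoate | CC(C)(C)OC(=O)CCC[C@@H](O)CCC=C
F3 | step 7 | tert-butyl 4-[(2R,5S)-5-(hydroxymethyl)oxolan-2-yl]butanoate | CC(C)(C)OC(=O)CCC[C@@H]1CC[C@@H](CO)O1
F4 | step 5 | tert-butyl (5R)-5,8-dihydroxyoctanoate | CC(C)(C)OC(=O)CCC[C@@H](O)CCCO
F5 | step 5 | tert-butyl (5R)-8-{[tert-butyl(dimethyl)silyl]oxy}-5-hydroxyoctanoate | CC(C)(C)OC(=O)CCC[C@@H](O)CCCO[Si](C)(C)C(C)(C)C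
F6 | step 5 | tert-butyl (5R)-8-{[tert-butyl(dimethyl)silyl]oxy}-5-({(Z)-2-[(S)-4-methylbenzenesulfinyl]ethenyl}oxy)octanoate | CC(C)(C)OC(=O)CCC[C@@H](O/C=C\[S@](=O)c1ccc(C)cc1)CCCO[Si](C)(C)C(C)(C)C
F7 | step 5 | tert-butyl (5R)-8-hydroxy-5-({(Z)-2-[(S)-4-methylbenzenesulfinyl]ethenyl}oxy)octanoate | CC(C)(C)OC(=O)CCC[C@@H](O/C=C\[S@](=O)c1ccc(C)cc1)CCCO
F8 | step 14 | (8E)-9-iodonon-8-en-1-ol | OCCCCCCC/C=C/I
F9 | step 14 | methyl 4-[(2R,5S)-5-[(3E)-11-hydroxyundec-3-en-1-yn-1-yl]oxolan-2-yl]butanoate | COC(=O)CCC[C@@H]1CC[C@@H](C#C/C=C/CCCCCCCO)O1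
F10 | step 14 | methyl 4-[(2R,5S)-5-[(3E)-11-oxoundec-3-en-1-yn-1-yl]oxolan-2-yl]butanoate | COC(=O)CCC[C@@H]1CC[C@@H](C#C/C=C/CCCCCCC=O)O1
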